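The synthesis rests on cutting both C–CH3 bonds of the tertiary carbinol. The cis CH=CH that joins C3' of ring A to the carbinol carbon, together with the adjacent C4' phenol oxygen, is recognised as C4=C3, C2 and O1 of a coumarin, so the Z geometry is held in a six-membered lactone until the last step. Twofold methyl addition to the lactone carbonyl of 5-hydroxy-6-[(E)-4-hydroxycinnamoyl]-7-methoxycoumarin then opens the pyranone and gives the target in one operation, the two phenols being masked in the flask as phenoxides. This precursor, a coumarin carrying the complete chalcone, comes from 5-methoxyresorcinol by formylation, Wittig lactonisation, Fries acetyl shift and Claisen–Schmidt condensation.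

Key step: step 8

Remark: the phenoxides formed in step 8 are drawn as lithium salts, although with CeCl3 present the counter-ions are probably mixed lithium and cerium species.

Step 1
Reactants: 1 5-methoxyresorcinol
Product: 2 1-methoxy-3,5-bis(methoxymethoxy)benzene
Conditions: NaH, MOMCl, DMF, 0 °C to rt
Reagents that add atoms: chloromethyl methyl ether, COCCl
Why: Twofold Williamson-type O-alkylation of the sodium phenoxides with the reactive α-chloro ether (MOM protection) should be clean and installs the two strongest directing groups for the metalation that follows.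

Step 2
Reactants: 2 1-methoxy-3,5-bis(methoxymethoxy)benzene
Product: 4 4-methoxy-2,6-bis(methoxymethoxy)benzaldehyde, via aryllithium 3 (not isolated)
Conditions: n-BuLi, TMEDA, THF, 0 °C; DMF, 0 °C to rt; H2O
Reagents that add atoms: N,N-dimethylformamide, CN(C)C=O
Why: Directed ortho-metalation should occur at the carbon flanked by the two chelating OMOM groups, which direct more strongly together than an OMOM/OMe pair, and the aryllithium is then formylated by DMF (Bouveault-type formylation).

Step 3
Reactants: 4 4-methoxy-2,6-bis(methoxymethoxy)benzaldehyde
Product: 5 2,6-dihydroxy-4-methoxybenzaldehyde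
Conditions: HCl (cat.), MeOH, 50 °C
Reagents that add atoms: none
Why: Acid-catalysed transacetalisation to methanol (acetal cleavage) removes both MOM groups, while the aryl methyl ether and the hydrogen-bonded aldehyde are stable to dilute acid.

Step 4
Reactants: 5 2,6-dihydroxy-4-methoxybenzaldehyde; 6 ethyl (triphenylphosphoranylidene)acetate
Product: 8 5-hydroxy-7-methoxycoumarin, via E-cinnamate ester 7 (not isolated)
Conditions: PhNEt2, reflux
Reagents that add atoms: none
Why: Wittig olefination with the stabilised ylide, followed by thermal E to Z isomerisation and lactonisation (Wittig lactonisation route to coumarins), builds the pyranone, and because the two phenols are equivalent only one coumarin can form.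

Step 5
Reactants: 8 5-hydroxy-7-methoxycoumarin
Product: 9 5-acetoxy-7-methoxycoumarin
Conditions: Ac2O, pyridine, DMAP (cat.), rt
Reagents that add atoms: acetic anhydride, CC(=O)OC(C)=O
Why: DMAP-catalysed O-acylation of the only free phenol is routine and provides the aryl ester needed for the acyl shift.

Step 6
Reactants: 9 5-acetoxy-7-methoxycoumarin
Product: 10 6-acetyl-5-hydroxy-7-methoxycoumarin
Conditions: TiCl4, PhCl, 100 °C; then 1 M HCl
Reagents that add atoms: none
Why: The Fries rearrangement under TiCl4 should deliver the acetyl group to C6, the only free carbon ortho to the C5 oxygen (C4a is quaternary), because the product is held as a six-membered titanium chelate that favours ortho over para (C8) migration, as in the known shift of 5-acetoxycoumarins to 6-acetyl-5-hydroxycoumarins.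

Step 7
Reactants: 10 6-acetyl-5-hydroxy-7-methoxycoumarin; 11 4-hydroxybenzaldehyde
Product: 13 5-hydroxy-6-[(E)-4-hydroxycinnamoyl]-7-methoxycoumarin, via aldol adduct 12 (not isolated)
Conditions: dry HCl, EtOH, 0 °C to rt
Reagents that add atoms: none
Why: The acid-catalysed Claisen–Schmidt condensation (enol of the methyl ketone onto the non-enolisable aldehyde, then dehydration) tolerates free phenols, leaves the acid-stable lactone closed, and should give the conjugated enone as the thermodynamically preferred E isomer.

Step 8
Reactants: 13 5-hydroxy-6-[(E)-4-hydroxycinnamoyl]-7-methoxycoumarin; 14 methyllithium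
Product: 17 target, via dilithium bisphenoxide 15 (not isolated), via ring-opened Z-enone 16 (not isolated)
Conditions: MeLi (2.0 equiv), THF, −78 °C; then added to MeLi/anhydrous CeCl3 (4.5 equiv each), THF, −78 to 0 °C; cold satd aq NH4Cl, pH 7 phosphate buffer; chromatography on C18 silica, light excluded
Reagents that add atoms: methyllithium, [Li]C
Why: After two equivalents of 14 have turned the phenols into dianion 15, methylcerium dichloride (made in the flask from further 14 and CeCl3) adds 1,2 to the lactone C2 carbonyl, the hemiketal alkoxide collapses with loss of the C8a aryloxide to the Z-enone methyl ketone 16, and a second 1,2-addition to that unhindered ketone gives the tertiary alkoxide, so that two methyl groups from 14 sit on the carbinol carbon before protonation on work-up. The closest known reaction type is the twofold addition of methyllithium or methylmagnesium halides to coumarins, which gives cis-2-(3-hydroxy-3-methylbut-1-enyl)phenols. No ring is closed (the pyranone is opened) and no stereocentre is created; the Z geometry of the C4=C3 bond, enforced by the six-membered lactone, should carry over because that π bond is never broken and the push–pull enone 16 is consumed at low temperature before it can rotate. The step needs chemoselectivity for the lactone over the chalcone: the ring B phenoxide is conjugated through the styryl unit with the ketone and lowers the electrophilicity of both the enone β-carbon and the carbonyl, while the C5 phenoxide chelated to that carbonyl and the flanking C7 methoxy group leave the twisted, di-ortho-substituted aryl ketone shielded, so the unhindered aryl ester carbonyl, although it also receives some donation from the C5 oxygen, should remain the most accessible acyl carbon. CeCl3 provides a weakly basic, oxophilic methyl donor that favours carbonyl addition over conjugate addition at C4 and over enolisation of 16, and the buffered, acid-free work-up and neutral support are intended to prevent cyclodehydration of the product to the 2,2-dimethylchromene.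

Compound list

1 | 5-methoxyresorcinol (5-methoxybenzene-1,3-diol) | COc1cc(O)cc(O)c1 | starting material
2 | 1-methoxy-3,5-bis(methoxymethoxy)benzene | COCOc1cc(OC)cc(OCOC)c1 | intermediate
3 | [4-methoxy-2,6-bis(methoxymethoxy)phenyl]lithium (not isolated) | COCOc1cc(OC)cc(OCOC)c1[Li] | intermediate
4 | 4-methoxy-2,6-bis(methoxymethoxy)benzaldehyde | COCOc1cc(OC)cc(OCOC)c1C=O | intermediate
5 | 2,6-dihydroxy-4-methoxybenzaldehyde | COc1cc(O)c(C=O)c(O)c1 | intermediate
6 | ethyl (triphenylphosphoranylidene)acetate | CCOC(=O)C=P(c1ccccc1)(c1ccccc1)c1ccccc1 | starting material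
7 | ethyl (E)-3-(2,6-dihydroxy-4-methoxyphenyl)prop-2-enoate (not isolated) | CCOC(=O)/C=C/c1c(O)cc(OC)cc1O | intermediate
8 | 5-hydroxy-7-methoxycoumarin | COc1cc(O)c2ccc(=O)oc2c1 | intermediate
9 | 5-acetoxy-7-methoxycoumarin (7-methoxy-2-oxo-2H-chromen-5-yl acetate) | COc1cc(OC(C)=O)c2ccc(=O)oc2c1 | intermediate
10 | 6-acetyl-5-hydroxy-7-methoxycoumarin | COc1cc2oc(=O)ccc2c(O)c1C(C)=O | intermediate
11 | 4-hydroxybenzaldehyde | O=Cc1ccc(O)cc1 | starting material
12 | racemic 5-hydroxy-6-[3-hydroxy-3-(4-hydroxyphenyl)propanoyl]-7-methoxycoumarin (not isolated) | COc1cc2oc(=O)ccc2c(O)c1C(=O)CC(O)c1ccc(O)cc1 | intermediate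
13 | 5-hydroxy-6-[(E)-4-hydroxycinnamoyl]-7-methoxycoumarin | COc1cc2oc(=O)ccc2c(O)c1C(=O)/C=C/c1ccc(O)cc1 | intermediate
14 | methyllithium | [Li]C | starting material
15 | dilithium bisphenoxide of 13 (not isolated) | COc1cc2oc(=O)ccc2c([O-])c1C(=O)/C=C/c1ccc([O-])cc1.[Li+].[Li+] | intermediate
16 | trilithium triphenoxide of (E)-1-[2,4-dihydroxy-6-methoxy-3-[(Z)-3-oxobut-1-enyl]phenyl]-3-(4-hydroxyphenyl)prop-2-en-1-one (not isolated) | COc1cc([O-])c(/C=C\C(C)=O)c([O-])c1C(=O)/C=C/c1ccc([O-])cc1.[Li+].[Li+].[Li+] | intermediate
17 | (E)-1-[2,4-dihydroxy-3-[(Z)-3-hydroxy-3-methylbut-1-enyl]-6-methoxyphenyl]-3-(4-hydroxyphenyl)prop-2-en-1-one | COc1cc(O)c(/C=C\C(C)(C)O)c(O)c1C(=O)/C=C/c1ccc(O)cc1 | target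

Total step count: 8 steps.
Longest linear sequence: 8 steps (1 to 17); compounds 6, 11 and 14 are purchased.

Steps most likely to fail

Step 8. Methyl transfer may go to the chalcone carbonyl or its β-carbon if phenoxide masking is not sufficient, and the reaction may stop after the first addition. Rotation about the former C3–C4 bond at the push–pull enone stage would erode the Z geometry, and acid-triggered cyclodehydration could occur during isolation. The fallback sets out from 10 and returns at 17 by reversing the order, so that no enone is present when the methyl nucleophile is used. Ketone 10 is treated with LiN(SiMe3)2 (2.1 equiv, THF, −78 °C) to give the dilithium phenoxide–enolate F1, in which the acetyl group is shielded as its enolate. MeLi/CeCl3 under the conditions of step 8, followed by buffered work-up, should then give 1-[2,4-dihydroxy-3-[(Z)-3-hydroxy-3-methylbut-1-enyl]-6-methoxyphenyl]ethanone F2. A Claisen–Schmidt condensation of F2 with 11 under excess LiN(SiMe3)2 in THF (−78 °C to rt, NH4Cl quench), a protecting-group-free and acid-free variant known for polyhydroxyacetophenones, should give 17 directly.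

Step 7. The hindered, chelated acetyl group may enolise sluggishly, the acid may promote oxa-Michael closure of the 2'-hydroxychalcone to the flavanone, or the phenolic aldehyde may self-condense. The fallback sets out from 8 and returns at 13, bringing in the enone by C-acylation instead of condensation. Purchased (E)-4-acetoxycinnamic acid F3 is converted with (COCl)2 and catalytic DMF into (E)-4-acetoxycinnamoyl chloride F4. This O-acylates 8 (Et3N, DMAP, CH2Cl2) to give 7-methoxy-2-oxo-2H-chromen-5-yl (E)-3-(4-acetoxyphenyl)prop-2-enoate F5. A TiCl4-mediated Fries shift (PhCl, 100 °C), of the Lewis-acid type that converts aryl cinnamates into 2'-hydroxychalcones, should give 6-[(E)-4-acetoxycinnamoyl]-5-hydroxy-7-methoxycoumarin F6. Methanolysis of the aryl acetate (K2CO3, MeOH, 0 °C, then dilute HCl) returns to 13.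

Step 6. The acyl group may migrate to C8 (para to the C5 oxygen) instead of C6, the Lewis acid may cleave the C7 methyl ether once the chelating ketone is in place, or simple deacylation may return the phenol. The fallback sets out from 8 and returns at 10, using an ortho-specific formylation in place of the acyl shift. Magnesium-mediated ortho-formylation (MgCl2, Et3N, paraformaldehyde, MeCN, reflux), which can only reach C6, should give 6-formyl-5-hydroxy-7-methoxycoumarin F7. MeTi(OiPr)3 (THF, −40 to 0 °C), a methyl donor that adds to aldehydes but spares lactones, should give racemic 5-hydroxy-6-(1-hydroxyethyl)-7-methoxycoumarin F8. Oxidation of the benzylic alcohol with MnO2 (CH2Cl2, rt) rejoins the route at 10.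

Further compounds
F1 | step 8 | dilithium phenoxide–enolate of 10 | COc1cc2oc(=O)ccc2c([O-])c1C([O-])=C.[Li+].[Li+]
F2 | step 8 | 1-[2,4-dihydroxy-3-[(Z)-3-hydroxy-3-methylbut-1-enyl]-6-methoxyphenyl]ethanone | COc1cc(O)c(/C=C\C(C)(C)O)c(O)c1C(C)=O
F3 | step 7 | (E)-4-acetoxycinnamic acid (purchased) | CC(=O)Oc1ccc(/C=C/C(=O)O)cc1
F4 | step 7 | (E)-4-acetoxycinnamoyl chloride | CC(=O)Oc1ccc(/C=C/C(=O)Cl)cc1
F5 | step 7 | 7-methoxy-2-oxo-2H-chromen-5-yl (E)-3-(4-acetoxyphenyl)prop-2-enoate | COc1cc(OC(=O)/C=C/c3ccc(OC(C)=O)cc3)c2ccc(=O)oc2c1
F6 | step 7 | 6-[(E)-4-acetoxycinnamoyl]-5-hydroxy-7-methoxycoumarin | COc1cc2oc(=O)ccc2c(O)c1C(=O)/C=C/c1ccc(OC(C)=O)cc1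
F7 | step 6 | 6-formyl-5-hydroxy-7-methoxycoumarin | COc1cc2oc(=O)ccc2c(O)c1C=O
F8 | step 6 | racemic 5-hydroxy-6-(1-hydroxyethyl)-7-methoxycoumarin | COc1cc2oc(=O)ccc2c(O)c1C(C)O
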